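I start by counting reagent. In this flask a substrate that becomes first product or other mono adduct takes one reagent, and a double product takes a second. So I reckon the reagent left, R in percent of the substrate charged, as the excess of reagent over substrate, 30.0 %, plus the substrate A still present, minus the double product D.

- larch: substrate 0.16 M; reagent 1.3 equiv; the very flask that is asked about, followed so far
- flask: substrate 0.16 M; reagent 1.30 equiv; time 5.0 d

larch run (percent of the substrate charged)

| time / h | substrate / % | first product / % | other mono adduct / % |
|---|---|---|---|
| 6.00 | 85.7 | 9.3 | 3.0 |
| 12.0 | 76.0 | 14.2 | 5.8 |
| 20.0 | 65.5 | 14.6 | 6.3 |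
| 25.0 | 59.9 | 13.2 | 7.3 |
| 30.0 | 56.5 | 13.3 | 8.7 |
| 40.0 | 49.5 | 10.1 | 8.9 |

(readings scatter by 0.5 percentage points)

1. substrate at 5.0 d, in percent of the substrate charged
2. first product at 5.0 d, in percent of the substrate charged
3. other mono adduct at 5.0 d, in percent of the substrate charged
4. double product at 5.0 d, in percent of the substrate charged



Is reagent short? The charge of 1.30 equiv is less than the two equivalents that full double addition takes, so reagent is the limiting reagent for double product.

How far has the larch flask gone? Double product is not read. At 40.0 h the three readings leave a gap of 31.5 %, and D is some share of that gap. If the gap were all D, R would be 48.0 %, about level with substrate, and any other content of the gap raises R.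

I expect both substrate and reagent to remain at 5.0 d, and I read D as a share of the gap, not as the gap itself.

The forecast gives substrate 32 %, first product 8.8 %, other mono adduct 11 % and double product 48 %, saying “Reagent is the limit”. On my balance that pair leaves R = 14.0 %.

At 5.0 d the flask gives substrate 27.1 %, first product 2.21 %, other mono adduct 9.05 % and double product 30.2 %.

    substrate + reagent ⇌ first product + by-product (K = 2.00, k = 0.00158 M⁻¹ min⁻¹)
    substrate + reagent → other mono adduct + by-product (k = 5.24 × 10⁻⁴ M⁻¹ min⁻¹)
    reagent + first product → double product + by-product (k = 0.00364 M⁻¹ min⁻¹)
    reagent + other mono adduct → double product + by-product (k = 0.00204 M⁻¹ min⁻¹)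
    2 substrate → self-condensation product (k = 7.17 × 10⁻⁶ M⁻¹ min⁻¹)
    first product + by-product → side product (k = 0.00733 M⁻¹ min⁻¹)

The balance gives R = 26.8 %, which is 20.6 % of the reagent's own charge. Substrate that went to self-condensation product, 0.412 %, took no reagent, so it is added, which gives 20.9 %, and the flask holds 21.0 %. The flask's gap is 61.6 %, where side product at 31.0 % and self-condensation product stand beside double product. The neighbour charged with 2.20 equiv has an excess of 120 %, so its substrate 7.66 %, self-condensation product 0.210 % and double product 52.2 % give 34.4 % of its own charge, and that flask holds 34.4 % of reagent.

The earlier runs and the new flask were generated by integration with constants of no real substance; noise was put on by code.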